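Ring A is disconnected across C1–C2 and C4–C5. The route exploits the C6 hydroxyl of ring A, which sits between the acetyl-bearing C1 and the aroyl-bearing C5: C5–C6–C1 is the core of a 1,3,5-triketone, while C2–C3–C4 comes from an alkynyl α-keto ester. One carbonate-mediated Michael–aldol–dehydration cascade forms both bonds and delivers the fully substituted phenol at the arene oxidation level. Its precursors are 1-[2,6-bis(benzyloxy)phenyl]hexane-1,3,5-trione and benzyl 6-(tert-butyldimethylsilyloxy)-2-oxohex-3-ynoate. All phenol and carboxyl protection is benzyl, so that, after oxidation of the side chain, one neutral hydrogenolysis releases the target.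

Key step: step 4

Remark: the target is achiral, so no stereocentre has to be set; alcohol 13 and the keto acids 15 and 16 are drawn in their open forms, although cyclic hemiketal or lactol tautomers may be present in equilibrium.

Step 1
Reactants: 1 methyl 2,6-dihydroxybenzoate
Product: 2 methyl 2,6-bis(benzyloxy)benzoate
Conditions: BnBr, K2CO3, DMF, 60 °C
Reagents that add atoms: benzyl bromide, BrCc1ccccc1
Why: Williamson ether synthesis: carbonate in warm DMF deprotonates both hydrogen-bonded phenols, which are benzylated on oxygen while the methyl ester stays untouched.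

Step 2
Reactants: 3 pentane-2,4-dione (acetylacetone); 2 methyl 2,6-bis(benzyloxy)benzoate
Product: 5 1-[2,6-bis(benzyloxy)phenyl]hexane-1,3,5-trione, via dilithium dianion 4 (not isolated)
Conditions: 3 (2.5 equiv), LiN(iPr)2 (5 equiv), THF, 0 °C; then 2, 0 °C to rt; cold dilute aq HCl to pH 4
Reagents that add atoms: none
Why: Claisen-type acylation of a β-diketone dianion: the terminal carbanion of 4, its most basic and least hindered site, attacks the ester carbonyl of 2, the excess dianion holds the more acidic triketone as its enolate until the quench, and the quench is kept cold and mild to avoid cyclodehydration to a 4-pyranone.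

Step 3
Reactants: 6 4-(tert-butyldimethylsilyloxy)but-1-yne; 7 dibenzyl oxalate
Product: 9 benzyl 6-(tert-butyldimethylsilyloxy)-2-oxohex-3-ynoate, via lithium acetylide 8 (not isolated)
Conditions: n-BuLi, THF, −78 °C; then added to 7 (2 equiv), THF, −78 °C; sat. aq NH4Cl at −78 °C
Reagents that add atoms: none
Why: Acylation of a lithium acetylide by an oxalate diester: the tetrahedral adduct is stable at −78 °C and collapses only on quench, so inverse addition to excess 7 should stop at the alkynyl α-keto ester.

Step 4
Reactants: 5 1-[2,6-bis(benzyloxy)phenyl]hexane-1,3,5-trione; 9 benzyl 6-(tert-butyldimethylsilyloxy)-2-oxohex-3-ynoate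
Product: 12 benzyl 4-acetyl-2-[2,6-bis(benzyloxy)benzoyl]-5-[2-(tert-butyldimethylsilyloxy)ethyl]-3-hydroxybenzoate, via Michael adduct 10 (not isolated), via cyclic aldol 11 (not isolated)
Conditions: Cs2CO3 (1.5 equiv), MeCN, 0 °C to rt, slow addition of 9; aq NH4Cl
Reagents that add atoms: none
Why: Cs2CO3 converts 5 into its cesium enolate, whose acetyl-side methylene C1 adds to the alkyne terminus C2 of 9 (Michael addition to an ynone); protonation of the allenolate gives enedione 10, whose C2=C3 geometry equilibrates through the C1 dienolate until C1 and C4 are cis. The aroyl-side methylene C5 then attacks the very electrophilic keto ester carbonyl C4 to give aldol 11, and E1cB loss of water followed by enolisation at C6 should furnish phenol 12 without any oxidant, because the alkyne already carries the oxidation level of the arene. The closest known reaction type is the base-mediated (3+3) Michael–aldol benzannulation of alkynones with 1,3-bis-nucleophilic tricarbonyl compounds such as 3-oxoglutarates. Ring A closes by a 6-exo-trig aldol of the C5 enolate onto C4, allowed by Baldwin's rules for enolates, and no stereocentre survives because those of 11 are erased on aromatisation. The step needs C1 and not C5 as the conjugate donor: C1 is flanked only by a methyl ketone, whereas C5 lies beside the out-of-plane 2,6-bis(benzyloxy)phenyl ketone, whose benzyloxy groups shield it more than smaller ethers would, and once C1 is bonded to C2 only C5 is acidic enough to reach C4. The silyl ether keeps the propargylic position non-acidic, where an ester arm would isomerise the alkyne to an allene, and working at or below room temperature keeps the ortho-hydroxy benzophenone from displacing a benzyloxy group to give a xanthone.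

Step 5
Reactants: 12 benzyl 4-acetyl-2-[2,6-bis(benzyloxy)benzoyl]-5-[2-(tert-butyldimethylsilyloxy)ethyl]-3-hydroxybenzoate
Product: 13 benzyl 4-acetyl-2-[2,6-bis(benzyloxy)benzoyl]-3-hydroxy-5-(2-hydroxyethyl)benzoate
Conditions: HF·pyridine, pyridine, THF, 0 °C to rt
Reagents that add atoms: none
Why: Fluoride-induced cleavage of a primary silyl ether, driven by the strong Si–F bond; the pyridine buffer keeps the medium mild enough for the benzyl ester, the benzyl ethers and both ketones.

Step 6
Reactants: 13 benzyl 4-acetyl-2-[2,6-bis(benzyloxy)benzoyl]-3-hydroxy-5-(2-hydroxyethyl)benzoate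
Product: 15 {2-acetyl-5-[(benzyloxy)carbonyl]-4-[2,6-bis(benzyloxy)benzoyl]-3-hydroxyphenyl}acetic acid, via arylacetaldehyde 14 (not isolated)
Conditions: TEMPO (0.2 equiv), PhI(OAc)2 (2.5 equiv), MeCN/H2O 1:1, rt
Reagents that add atoms: water, O
Why: Oxoammonium (TEMPO) oxidation with PhI(OAc)2 as terminal oxidant in aqueous acetonitrile: the primary alcohol is oxidised to aldehyde 14, whose hydrate is oxidised on to the acid, while the electron-poor, doubly hydrogen-bonded phenol, the ketones and the benzyl groups should be inert.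

Step 7
Reactants: 15 {2-acetyl-5-[(benzyloxy)carbonyl]-4-[2,6-bis(benzyloxy)benzoyl]-3-hydroxyphenyl}acetic acid
Product: 16 huanglongmycin D, 4-acetyl-5-(carboxymethyl)-2-(2,6-dihydroxybenzoyl)-3-hydroxybenzoic acid
Conditions: H2 (1 atm), 10% Pd/C, EtOAc, rt
Reagents that add atoms: none
Why: Catalytic hydrogenolysis of two aryl benzyl ethers and one benzyl ester over Pd/C under neutral conditions; the hindered, hydrogen-bonded diaryl ketone and acetyl group should be reduced far more slowly, and no acid or base is present that could close the acetic acid arm onto the acetyl group.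

Compound list
1 | methyl 2,6-dihydroxybenzoate | COC(=O)c1c(O)cccc1O | starting material
2 | methyl 2,6-bis(benzyloxy)benzoate | COC(=O)c1c(OCc2ccccc2)cccc1OCc1ccccc1 | intermediate
3 | pentane-2,4-dione (acetylacetone) | CC(=O)CC(C)=O | starting material
4 | dilithium salt of the pentane-2,4-dione dianion (terminal carbon and central carbon deprotonated, drawn as the dienediolate) | [Li+].[Li+].C=C([O-])C=C(C)[O-] | intermediate (not isolated)
5 | 1-[2,6-bis(benzyloxy)phenyl]hexane-1,3,5-trione | CC(=O)CC(=O)CC(=O)c1c(OCc2ccccc2)cccc1OCc1ccccc1 | intermediate (key-step precursor)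
6 | 4-(tert-butyldimethylsilyloxy)but-1-yne | C#CCCO[Si](C)(C)C(C)(C)C | starting material
7 | dibenzyl oxalate | O=C(OCc1ccccc1)C(=O)OCc1ccccc1 | starting material
8 | [4-(tert-butyldimethylsilyloxy)but-1-yn-1-yl]lithium | [Li]C#CCCO[Si](C)(C)C(C)(C)C | intermediate (not isolated)
9 | benzyl 6-(tert-butyldimethylsilyloxy)-2-oxohex-3-ynoate | O=C(OCc1ccccc1)C(=O)C#CCCO[Si](C)(C)C(C)(C)C | intermediate (key-step precursor)
10 | benzyl (3Z)-5-acetyl-8-[2,6-bis(benzyloxy)phenyl]-4-[2-(tert-butyldimethylsilyloxy)ethyl]-2,6,8-trioxooct-3-enoate (keto form drawn; C5 of the chain racemic) | CC(=O)C(C(=O)CC(=O)c1c(OCc2ccccc2)cccc1OCc1ccccc1)/C(CCO[Si](C)(C)C(C)(C)C)=C\C(=O)C(=O)OCc1ccccc1 | intermediate (not isolated)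
11 | benzyl 4-acetyl-6-[2,6-bis(benzyloxy)benzoyl]-3-[2-(tert-butyldimethylsilyloxy)ethyl]-1-hydroxy-5-oxocyclohex-2-ene-1-carboxylate (mixture of diastereomers, all stereocentres lost on aromatisation) | CC(=O)C1C(=O)C(C(=O)c2c(OCc3ccccc3)cccc2OCc2ccccc2)C(O)(C(=O)OCc2ccccc2)C=C1CCO[Si](C)(C)C(C)(C)C | intermediate (not isolated)
12 | benzyl 4-acetyl-2-[2,6-bis(benzyloxy)benzoyl]-5-[2-(tert-butyldimethylsilyloxy)ethyl]-3-hydroxybenzoate | CC(=O)c1c(CCO[Si](C)(C)C(C)(C)C)cc(C(=O)OCc2ccccc2)c(C(=O)c2c(OCc3ccccc3)cccc2OCc2ccccc2)c1O | intermediate (key-step product)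
13 | benzyl 4-acetyl-2-[2,6-bis(benzyloxy)benzoyl]-3-hydroxy-5-(2-hydroxyethyl)benzoate | CC(=O)c1c(CCO)cc(C(=O)OCc2ccccc2)c(C(=O)c2c(OCc3ccccc3)cccc2OCc2ccccc2)c1O | intermediate
14 | benzyl 4-acetyl-2-[2,6-bis(benzyloxy)benzoyl]-3-hydroxy-5-(2-oxoethyl)benzoate | CC(=O)c1c(CC=O)cc(C(=O)OCc2ccccc2)c(C(=O)c2c(OCc3ccccc3)cccc2OCc2ccccc2)c1O | intermediate (not isolated)
15 | {2-acetyl-5-[(benzyloxy)carbonyl]-4-[2,6-bis(benzyloxy)benzoyl]-3-hydroxyphenyl}acetic acid | CC(=O)c1c(CC(=O)O)cc(C(=O)OCc2ccccc2)c(C(=O)c2c(OCc3ccccc3)cccc2OCc2ccccc2)c1O | intermediate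
16 | huanglongmycin D, 4-acetyl-5-(carboxymethyl)-2-(2,6-dihydroxybenzoyl)-3-hydroxybenzoic acid | CC(=O)c1c(CC(=O)O)cc(C(=O)O)c(C(=O)c2c(O)cccc2O)c1O | target

Total step count: 7. Longest linear sequence: 6 steps (steps 1, 2, 4, 5, 6, 7); the ynone branch (step 3) joins at step 4.

Steps most likely to fail

Step 4. The site selectivity of the first conjugate addition may erode or invert, with the aroyl-side methylene C5 adding to the alkyne; this would exchange the acetyl and aroyl groups on ring A. The fallback sets out from triketone 5 and comes back at arene 12, and turns that preference to use by transposing the two electrophilic termini. Benzyl propiolate is lithiated with LiN(SiMe3)2 in THF at −78 °C and added to 3-(tert-butyldimethylsilyloxy)propanal to give racemic benzyl 4-hydroxy-6-(tert-butyldimethylsilyloxy)hex-2-ynoate F1. MnO2 in CH2Cl2 oxidises this to benzyl 6-(tert-butyldimethylsilyloxy)-4-oxohex-2-ynoate F2. In F2 the ester sits on the alkyne carbon that accepts the nucleophile (β to the ketone) and the silyloxyethyl chain on the ketone carbon. Under Cs2CO3 in MeCN, C5 as conjugate donor and C1 as aldol partner therefore build the same C4–C5 and C1–C2 bonds and give 12.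

Step 2. Attack of the dianion on the doubly ortho-substituted ester carbonyl may be too slow, so that the dianion is consumed by proton transfer while ester 2 is recovered. The fallback sets out from acetylacetone 3 (as its dianion 4) and comes back at triketone 5, replacing the ester by a far more reactive aldehyde. Commercial 2,6-dihydroxybenzaldehyde is benzylated as in step 1 (BnBr, K2CO3, DMF) to 2,6-bis(benzyloxy)benzaldehyde F3. Aldol addition of 4 to F3 (THF, −78 to 0 °C) should give 6-[2,6-bis(benzyloxy)phenyl]-6-hydroxyhexane-2,4-dione F4. Oxidation of the benzylic alcohol with MnO2 in CH2Cl2 then gives 5.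

Step 6. The oxidant may attack the free phenol of ring A, whose para position C3 is unsubstituted, or the transient aldehyde may be diverted by aldol reaction with the neighbouring acetyl group before it is hydrated and oxidised. The fallback sets out from alcohol 13 and comes back at target 16, capping the phenol first and oxidising in two separate stages. Selective O-benzylation of the phenol (BnBr, K2CO3, DMF, rt) gives benzyl 4-acetyl-3-(benzyloxy)-2-[2,6-bis(benzyloxy)benzoyl]-5-(2-hydroxyethyl)benzoate F5. Dess–Martin periodinane with NaHCO3 in CH2Cl2 gives benzyl 4-acetyl-3-(benzyloxy)-2-[2,6-bis(benzyloxy)benzoyl]-5-(2-oxoethyl)benzoate F6. Pinnick oxidation (NaClO2, NaH2PO4, 2-methyl-2-butene, t-BuOH/H2O) gives {2-acetyl-3-(benzyloxy)-5-[(benzyloxy)carbonyl]-4-[2,6-bis(benzyloxy)benzoyl]phenyl}acetic acid F7. Hydrogenolysis under the conditions of step 7 then removes all four benzyl groups and gives 16.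

Further compounds
F1 | step 4 | benzyl 4-hydroxy-6-(tert-butyldimethylsilyloxy)hex-2-ynoate (racemic) | O=C(OCc1ccccc1)C#CC(O)CCO[Si](C)(C)C(C)(C)C
F2 | step 4 | benzyl 6-(tert-butyldimethylsilyloxy)-4-oxohex-2-ynoate | O=C(OCc1ccccc1)C#CC(=O)CCO[Si](C)(C)C(C)(C)C
F3 | step 2 | 2,6-bis(benzyloxy)benzaldehyde | O=Cc1c(OCc2ccccc2)cccc1OCc1ccccc1
F4 | step 2 | 6-[2,6-bis(benzyloxy)phenyl]-6-hydroxyhexane-2,4-dione (racemic) | CC(=O)CC(=O)CC(O)c1c(OCc2ccccc2)cccc1OCc1ccccc1
F5 | step 6 | benzyl 4-acetyl-3-(benzyloxy)-2-[2,6-bis(benzyloxy)benzoyl]-5-(2-hydroxyethyl)benzoate | CC(=O)c1c(CCO)cc(C(=O)OCc2ccccc2)c(C(=O)c2c(OCc3ccccc3)cccc2OCc2ccccc2)c1OCc1ccccc1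
F6 | step 6 | benzyl 4-acetyl-3-(benzyloxy)-2-[2,6-bis(benzyloxy)benzoyl]-5-(2-oxoethyl)benzoate | CC(=O)c1c(CC=O)cc(C(=O)OCc2ccccc2)c(C(=O)c2c(OCc3ccccc3)cccc2OCc2ccccc2)c1OCc1ccccc1
F7 | step 6 | {2-acetyl-3-(benzyloxy)-5-[(benzyloxy)carbonyl]-4-[2,6-bis(benzyloxy)benzoyl]phenyl}acetic acid | CC(=O)c1c(CC(=O)O)cc(C(=O)OCc2ccccc2)c(C(=O)c2c(OCc3ccccc3)cccc2OCc2ccccc2)c1OCc1ccccc1
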